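**Retrosynthetic overview**

1. The isoflavone pyranone ring is opened last: its C2 comes from DMF, and the bond between the C4 carbonyl and ring A comes from a Friedel–Crafts acylation of phloroglucinol with a (chroman-5-yl)acetic acid.
2. The strategy rests on the benzene ring of the chroman (C4a, C5, C6, C7, C8, C8a). It carries the carbon chain on C5, the ring CH2 on C4a, the ring oxygen on C8a and OH on C8, with C6 and C7 bearing H. This is the pattern of a 4,5-disubstituted 6-alkoxycyclohex-2-enone one dehydrogenation below the phenol.
3. That cyclohexenone is cut at C4a–C5 (Michael addition) and C6–C7 (aldol condensation) into 2-acetyl-6,6-dimethyl-5,6-dihydro-4H-pyran and methyl 4-oxobutanoate. The acetyl dihydropyran comes from acrolein and isobutene by hetero-Diels–Alder reaction, then α-lithiation and acetylation.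
4. Ring order: dihydropyran (the future chroman pyran ring), then the carbocycle by annulation and aromatisation, then the chromone pyranone. Ring A is bought as phloroglucinol.

Key step: step 3

Remark: the target has no stereocentre. The three centres of 10 form without control and are removed in step 4, so 10 is carried on as a diastereomer mixture. BF3·OEt2 in steps 6 and 7 is treated as a Lewis-acidic medium that does not enter the balanced equations.

**Route**

Step 1
Reactants: 1 acrolein; 2 isobutene
Product: 3 2,2-dimethyl-3,4-dihydro-2H-pyran
Conditions: 2 (excess), hydroquinone (cat.), neat, sealed autoclave, 180–200 °C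
Reagents that add atoms: none
Why: Thermal inverse-electron-demand hetero-Diels–Alder reaction with acrolein as the 1-oxadiene should bond oxygen to the more substituted, cation-stabilising alkene carbon and so give the 2,2-dimethyl regioisomer; no stereocentre is formed.

Step 2
Reactants: 3 2,2-dimethyl-3,4-dihydro-2H-pyran
Product: 6 1-(6,6-dimethyl-5,6-dihydro-4H-pyran-2-yl)ethan-1-one, via lithiated dihydropyran 4 (not isolated), via lithium hemiaminal adduct 5 (not isolated)
Conditions: t-BuLi, THF–pentane, −78 to 0 °C; then MeC(O)N(OMe)Me, −78 °C to rt; then H2O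
Reagents that add atoms: N-methoxy-N-methylacetamide, CC(=O)N(C)OC
Why: α-Lithiation of the cyclic enol ether at its O-bearing vinylic CH followed by Weinreb ketone synthesis should give the methyl ketone cleanly, because the chelated tetrahedral adduct 5 does not collapse before the quench and so cannot over-add.

Step 3
Reactants: 6 1-(6,6-dimethyl-5,6-dihydro-4H-pyran-2-yl)ethan-1-one; 7 methyl 4-oxobutanoate
Product: 10 methyl 2-(2,2-dimethyl-8-oxo-3,4,4a,5,8,8a-hexahydro-2H-chromen-5-yl)acetate (diastereomer mixture), via pyrrolidine enamine 8 (not isolated), via keto aldehyde 9 (not isolated)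
Conditions: 7 (1.5 equiv), pyrrolidine (1.5 equiv), 4 Å MS, 1,4-dioxane, 0 °C to rt; then 6, 90 °C, high concentration; then AcOH, NaOAc, H2O, 90 °C
Reagents that add atoms: none
Why: Pyrrolidine turns aldehyde 7 into enamine 8, whose nucleophilic carbon (the aldehyde α-carbon) adds to C3 of the dihydropyran in 6, the β-carbon of the α-alkoxy enone, directly or through the [4+2] aminal, and buffered hydrolysis releases keto aldehyde 9 with the future chroman C4a–C5 bond in place. Pyrrolidinium acetate then mediates aldol condensation of the ketone CH3 with the aldehyde carbonyl, and dehydration gives the C6=C7 double bond of cyclohexenone 10. The closest known reaction is the Stork enamine variant of the Robinson annulation of aldehydes with alkenyl methyl ketones to give 4-substituted cyclohex-2-enones. The carbocycle closes in the 6-(enolendo)-exo-trig mode, the only ketone enolisation that reaches the aldehyde through a ring larger than four atoms. Three stereocentres (C4a, C5, C8a) arise without control and are left as a mixture because step 4 removes all of them. Only regiochemistry is required and the polarity of the partners fixes it; the ring oxygen lowers the electrophilicity of the β-carbon by enol-ether donation, which is answered by a stoichiometric preformed enamine, high concentration and heat.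

Step 4
Reactants: 10 methyl 2-(2,2-dimethyl-8-oxo-3,4,4a,5,8,8a-hexahydro-2H-chromen-5-yl)acetate
Product: 11 methyl 2-(8-hydroxy-2,2-dimethylchroman-5-yl)acetate
Conditions: Pd(TFA)2 (5 mol%), 2-(dimethylamino)pyridine (10 mol%), TsOH·H2O (20 mol%), O2 (1 atm), DMSO, 80 °C
Reagents that add atoms: none
Why: Pd(II)-catalysed aerobic dehydrogenation of a cyclohexenone to a phenol should proceed by palladium enolate formation at C8a and β-hydride elimination of the C4a hydrogen, after which the 2,5-cyclohexadienone tautomerises through C5–H to the phenol and all three stereocentres disappear; the ester and the cyclic ether are inert here.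

Step 5
Reactants: 11 methyl 2-(8-hydroxy-2,2-dimethylchroman-5-yl)acetate
Product: 12 2-(8-hydroxy-2,2-dimethylchroman-5-yl)acetic acid
Conditions: LiOH·H2O, THF–H2O (degassed), rt, argon; then 1 M HCl
Reagents that add atoms: lithium hydroxide, [Li+].[OH-]
Why: Saponification of the methyl ester (BAc2) should be clean since the chroman ether is base-stable, with air excluded because the electron-rich phenolate is oxidisable.

Step 6
Reactants: 12 2-(8-hydroxy-2,2-dimethylchroman-5-yl)acetic acid; 13 phloroglucinol (anhydrous)
Product: 14 2-(8-hydroxy-2,2-dimethylchroman-5-yl)-1-(2,4,6-trihydroxyphenyl)ethan-1-one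
Conditions: 13 (1.5 equiv), BF3·OEt2 (as medium), 85 °C, argon; then aq. NaOAc
Reagents that add atoms: none
Why: Friedel–Crafts C-acylation of phloroglucinol by the arylacetic acid in BF3·OEt2 should stop at the mono-ketone, held as its BF2 chelate; the triphenol has only one kind of ring position and is far more nucleophilic than the chromanol ring, so neither regiochemistry nor self-acylation is a concern.

Step 7
Reactants: 14 2-(8-hydroxy-2,2-dimethylchroman-5-yl)-1-(2,4,6-trihydroxyphenyl)ethan-1-one
Product: 15 5,7-dihydroxy-3-(8-hydroxy-2,2-dimethylchroman-5-yl)-4H-chromen-4-one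
Conditions: BF3·OEt2, DMF, 50 °C; then MsCl, 75 °C; then H2O, 70 °C
Reagents that add atoms: N,N-dimethylformamide, CN(C)C=O
Why: Vilsmeier-type formylation of the BF2-activated methylene by the DMF–MsCl iminium salt, attack of an ortho hydroxyl on the aminomethylene carbon and loss of dimethylamine should close the pyranone (deoxybenzoin route to isoflavones); the two ortho hydroxyls are equivalent, so a single isoflavone is expected, and any O-formate is cleaved in the aqueous finish.

**Compound list**

1 | acrolein | C=CC=O | starting material
2 | isobutene | CC(C)=C | starting material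
3 | 2,2-dimethyl-3,4-dihydro-2H-pyran | CC1(C)CCC=CO1 | intermediate
4 | (6,6-dimethyl-5,6-dihydro-4H-pyran-2-yl)lithium | [Li]C1=CCCC(C)(C)O1 | intermediate (not isolated)
5 | lithium 1-(6,6-dimethyl-5,6-dihydro-4H-pyran-2-yl)-1-[methoxy(methyl)amino]ethan-1-olate (racemic) | CC(O[Li])(N(C)OC)C1=CCCC(C)(C)O1 | intermediate (not isolated)
6 | 1-(6,6-dimethyl-5,6-dihydro-4H-pyran-2-yl)ethan-1-one | CC(=O)C1=CCCC(C)(C)O1 | intermediate
7 | methyl 4-oxobutanoate | COC(=O)CCC=O | starting material
8 | methyl (E)-4-(pyrrolidin-1-yl)but-3-enoate | COC(=O)C/C=C/N1CCCC1 | intermediate (not isolated)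
9 | methyl 3-(2-acetyl-6,6-dimethyltetrahydro-2H-pyran-3-yl)-4-oxobutanoate (diastereomer mixture) | COC(=O)CC(C=O)C1CCC(C)(C)OC1C(C)=O | intermediate (not isolated)
10 | methyl 2-(2,2-dimethyl-8-oxo-3,4,4a,5,8,8a-hexahydro-2H-chromen-5-yl)acetate (diastereomer mixture, centres at C4a, C5, C8a undefined) | COC(=O)CC1C=CC(=O)C2OC(C)(C)CCC12 | intermediate
11 | methyl 2-(8-hydroxy-2,2-dimethylchroman-5-yl)acetate | COC(=O)Cc1ccc(O)c2OC(C)(C)CCc12 | intermediate
12 | 2-(8-hydroxy-2,2-dimethylchroman-5-yl)acetic acid | OC(=O)Cc1ccc(O)c2OC(C)(C)CCc12 | intermediate
13 | phloroglucinol | Oc1cc(O)cc(O)c1 | starting material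
14 | 2-(8-hydroxy-2,2-dimethylchroman-5-yl)-1-(2,4,6-trihydroxyphenyl)ethan-1-one | O=C(Cc1ccc(O)c2OC(C)(C)CCc12)c1c(O)cc(O)cc1O | intermediate
15 | 5,7-dihydroxy-3-(8-hydroxy-2,2-dimethylchroman-5-yl)-4H-chromen-4-one (achiral) | CC1(C)CCc2c(-c3coc4cc(O)cc(O)c4c3=O)ccc(O)c2O1 | target

**Step count**

Total steps: 7. Longest linear sequence: 7 steps (1 and 2 to 15); 7 and 13 enter as purchased materials.

**Steps most likely to fail**

Step 3. Conjugate addition may be too slow, because donation from the ring oxygen lowers the electrophilicity of the enone β-carbon, and self-condensation of the aldehyde enamine may then consume the nucleophile. The fallback sets out from 6 and 7 and comes back at 10, and it activates the acceptor instead of the donor. Aldehyde 7 is converted into its silyl enol ether, methyl (Z)-4-[(trimethylsilyl)oxy]but-3-enoate F1 (TMSCl, Et3N, DMF, 80 °C). TiCl4 (CH2Cl2, −78 °C) should chelate the ring oxygen and the carbonyl oxygen of 6, which switches off the enol-ether donation, and Mukaiyama–Michael addition of F1 then gives keto aldehyde 9, this time isolated after aqueous work-up. Catalytic pyrrolidine and AcOH (toluene, 60 °C) close 9 to 10 by aldol condensation.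

Step 4. Palladation at the hindered tertiary α-alkoxy carbon may be sluggish, so dehydrogenation may stall, or the electron-rich phenol may be oxidised further under O2. The fallback sets out from 10 and comes back at 11, and it replaces direct catalytic dehydrogenation by oxidation of an enol silane. Enone 10 is silylated (TBSOTf, Et3N, CH2Cl2, 0 °C) to the cross-conjugated silyl dienol ether methyl 2-[8-(tert-butyldimethylsilyloxy)-2,2-dimethyl-3,4,4a,5-tetrahydro-2H-chromen-5-yl]acetate F2. This cyclohexa-1,3-diene should be aromatised by DDQ (benzene, rt) to the aryl silyl ether methyl 2-[8-(tert-butyldimethylsilyloxy)-2,2-dimethylchroman-5-yl]acetate F3, in which the phenol is protected against over-oxidation. TBAF (THF, 0 °C) then gives 11.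

Step 1. Thermal dimerisation and polymerisation of acrolein may outrun cycloaddition to the unactivated alkene, and ene-type addition may compete. The fallback does not use 1 and 2; it sets out from purchased 5-bromopent-1-ene and acetone and comes back at 3. Pent-4-enylmagnesium bromide (Mg, THF) adds to acetone to give 2-methylhept-6-en-2-ol F4. Ozonolysis (O3, CH2Cl2, −78 °C; then Me2S) gives the lactol 6,6-dimethyltetrahydro-2H-pyran-2-ol F5, the ring tautomer of the hydroxy aldehyde. Mesylation and elimination (MsCl, Et3N, CH2Cl2, 0 °C to reflux) then give 3.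

**Further compounds**

F1 | step 3 | methyl (Z)-4-[(trimethylsilyl)oxy]but-3-enoate | COC(=O)C/C=C\O[Si](C)(C)C
F2 | step 4 | methyl 2-[8-(tert-butyldimethylsilyloxy)-2,2-dimethyl-3,4,4a,5-tetrahydro-2H-chromen-5-yl]acetate | COC(=O)CC1C=CC(O[Si](C)(C)C(C)(C)C)=C2OC(C)(C)CCC12
F3 | step 4 | methyl 2-[8-(tert-butyldimethylsilyloxy)-2,2-dimethylchroman-5-yl]acetate | COC(=O)Cc1ccc(O[Si](C)(C)C(C)(C)C)c2OC(C)(C)CCc12
F4 | step 1 | 2-methylhept-6-en-2-ol | CC(C)(O)CCCC=C
F5 | step 1 | 6,6-dimethyltetrahydro-2H-pyran-2-ol | CC1(C)CCCC(O)O1
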